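**Plan**

1. Retrosynthesis: in each tetrahydropyran (ring B left, ring C right; O1, C2 = CH carrying the cyclopentyl, C5 = alkylidene carbon, C6 = OCH2) the bonds O1–C2 and C5–C6 are cut, which removes two formaldehyde units. Then come C4–C5 of both rings (Negishi coupling to a C6 tetrabromodiene), C2–cyclopentane (aldol for ring A, allylation for ring D), the ring A carbinol–isopropenyl-carbon bond (carbonyl-ene) and the ring D isopropenyl bond (epoxide opening).
2. Enabling feature: in rings B and C the oxygen lies between an allylic CH2 (C6) on the vinylic C5 of a Z-alkylidene and a secondary C2 that is β to the cyclopentanol oxygen. O1–C6 is therefore a formaldehyde that can be clamped between a C5 alkenyl anion and an SN2-active C2; both rings share this, so one operation closes both.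
3. Forward order: succinaldehyde → tetrabromodiene (one CBr4 per aldehyde group) → two trans-selective couplings (both Z-bromoalkenes, unsymmetrical ends) → ring D (cyclopentenylation, anti epoxidation, CuI-catalysed isopropenyl Grignard opening) → ring A (syn aldol, carbonyl-ene) → rings B and C together → desilylation.
4. Stereochemistry: the two halves are epimers at the isopropenyl carbon and are made differently. Ring D has its hydroxyl trans to both neighbours (epoxide route); ring A has its hydroxyl cis to isopropenyl (ene closure).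
5. C2 and C2′ are laid down as syn carbinols next to the ring carbons (aldol with an (R)-thiazolidinethione; chair-type transfer from an (R)-allylsilane) and inverted in the key step. The Z geometry comes from the couplings and is carried through configurationally stable alkenyllithiums.

Key step: step 19

Assumption: 6-methylhept-5-enoic acid (19) and the two alkylzinc bromides 5 and 7 (THF solutions) are taken as commercial; cyclopentadiene (10) is cracked from commercial dicyclopentadiene.
Assumption: the antipode of the MOP ligand that delivers the (R)-silane 11 is used in step 6; (R)-MOP-phen is written for definiteness.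

**Route**

Step 1
Reactants: 1 2,5-dimethoxytetrahydrofuran
Product: 2 butanedial (succinaldehyde)
Conditions: H2O, 90 °C, 2 h; CH2Cl2 extraction, distillation, used fresh
Reagents that add atoms: water, O
Why: Acetal hydrolysis of the cyclic bis-acetal releases both aldehyde groups of the symmetric C4 unit that becomes the central chain.

Step 2
Reactants: 2 butanedial; 3 carbon tetrabromide
Product: 4 1,1,6,6-tetrabromohexa-1,5-diene
Conditions: CBr4 (4.4 equiv), PPh3 (8.8 equiv), CH2Cl2, 0 °C
Reagents that add atoms: carbon tetrabromide (second molecule, for the second aldehyde group), BrC(Br)(Br)Br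
Why: Twofold Ramirez dibromo-olefination (first stage of the Corey–Fuchs sequence) consumes one molecule of carbon tetrabromide per aldehyde group, two in all, and turns each aldehyde into a gem-dibromoalkene whose CBr2 carbon is the future C5 of a tetrahydropyran.

Step 3
Reactants: 4 1,1,6,6-tetrabromohexa-1,5-diene; 5 [2-(1,3-dioxolan-2-yl)ethyl]zinc bromide
Product: 6 2-[(3Z)-3,8,8-tribromoocta-3,7-dien-1-yl]-1,3-dioxolane
Conditions: 4 (3 equiv), 5 (1 equiv, THF), PdCl2(DPEphos) (3 mol%), THF, 0 → 23 °C; excess 4 recovered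
Reagents that add atoms: none
Why: trans-Selective Negishi monoalkylation of a 1,1-dibromoalkene: zerovalent palladium inserts into the C–Br bond trans to the chain, so the alkyl group enters trans and the remaining bromine is cis to the chain (3Z), the geometry the ring B alkylidene needs, while the excess of 4 keeps the coupling at one terminus.

Step 4
Reactants: 6 tribromodiene acetal; 7 (3-ethoxy-3-oxopropyl)zinc bromide
Product: 8 ethyl (4Z,8Z)-4,9-dibromo-11-(1,3-dioxolan-2-yl)undeca-4,8-dienoate
Conditions: 7 (1.3 equiv, THF), PdCl2(DPEphos) (3 mol%), THF, 23 °C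
Reagents that add atoms: none
Why: A second trans-selective Negishi monoalkylation at the remaining gem-dibromoalkene, which is far more reactive than the trisubstituted bromoalkene already present, sets the second Z-bromoalkene (ring C) and leaves the two ends differentiated as ester and acetal.

Step 5
Reactants: 8 dibromo diene ester
Product: 9 (4Z,8Z)-4,9-dibromo-11-(1,3-dioxolan-2-yl)undeca-4,8-dienal
Conditions: i-Bu2AlH (1.05 equiv), CH2Cl2, −78 °C; aq. KNaC4H4O6
Reagents that add atoms: none
Why: Partial hydride reduction of the ester stops at the aldehyde because the tetrahedral aluminium hemiacetal is stable at −78 °C; acetal and bromoalkenes are inert.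

Step 6
Reactants: 10 cyclopenta-1,3-diene
Product: 11 (R)-(cyclopent-2-en-1-yl)trichlorosilane
Conditions: HSiCl3 (1.2 equiv), [PdCl(C3H5)]2 (0.05 mol%), (R)-MOP-phen (0.2 mol%), neat, −30 → 0 °C; distilled
Reagents that add atoms: trichlorosilane, Cl[SiH](Cl)Cl
Why: Palladium-catalysed asymmetric 1,4-hydrosilylation of the diene through a π-allylpalladium silyl intermediate, in which the chiral monophosphine sets the silicon-bearing allylic stereocentre.

Step 7
Reactants: 9 dibromo diene aldehyde; 11 (R)-allylsilane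
Product: 12 (1S,4Z,8Z)-4,9-dibromo-1-[(1S)-cyclopent-2-en-1-yl]-11-(1,3-dioxolan-2-yl)undeca-4,8-dien-1-ol
Conditions: 11 (1.3 equiv), DMF, 0 °C, 12 h; aq. NaHCO3
Reagents that add atoms: none
Why: DMF-promoted allylation of the aldehyde by the allyltrichlorosilane through a closed six-membered chair transition state (Sakurai-type allylation via a hypervalent silicate): syn SE2′ transfer from silicon fixes the ring D carbon that bears the chain (S), and the ring-locked Z allyl unit gives the syn carbinol C2′ (S), the epimer required before the later inversion.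

Step 8
Reactants: 12 homoallylic alcohol
Product: 13 4-methylbenzenesulfonate of 12
Conditions: TsCl, DABCO, CH2Cl2, 0 → 23 °C
Reagents that add atoms: p-toluenesulfonyl chloride, Cc1ccc(cc1)S(=O)(=O)Cl
Why: Sulfonate ester formation turns C2′–OH into the leaving group for the key step and removes the hydroxyl that would otherwise direct the epoxidation to the wrong face.

Step 9
Reactants: 13 cyclopentenyl tosylate
Product: 14 anti-epoxide of 13
Conditions: mCPBA, NaHCO3, CH2Cl2, 0 °C
Reagents that add atoms: 3-chloroperoxybenzoic acid, OOC(=O)c1cccc(Cl)c1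
Why: Prilezhaev epoxidation of the strained cis-alkene on the face opposite to the bulky sulfonyloxyalkyl substituent (steric control) places the oxygen anti to the side chain, while the bromine-deactivated alkenes do not react.

Step 10
Reactants: 14 anti-epoxide; 15 isopropenylmagnesium bromide
Product: 16 (1S,4Z,8Z)-4,9-dibromo-11-(1,3-dioxolan-2-yl)-1-[(1S,2S,3S)-2-hydroxy-3-(prop-1-en-2-yl)cyclopentyl]undeca-4,8-dien-1-yl 4-methylbenzenesulfonate
Conditions: 15 (3 equiv), CuI (10 mol%), THF, −30 → −10 °C; cold aq. NH4Cl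
Reagents that add atoms: none
Why: Copper-catalysed Grignard opening of the epoxide by SN2 attack at the ring carbon remote from the side chain gives ring D with the hydroxyl trans to both neighbours and the isopropenyl group trans to the hydroxyl (inversion at the attacked carbon).

Step 11
Reactants: 16 ring D alcohol
Product: 17 tert-butyldimethylsilyl ether of 16
Conditions: TBSOTf, 2,6-lutidine, CH2Cl2, −78 °C
Reagents that add atoms: tert-butyldimethylsilyl trifluoromethanesulfonate, CC(C)(C)[Si](C)(C)OS(=O)(=O)C(F)(F)F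
Why: Silyl ether formation masks the ring D hydroxyl, which would otherwise compete in the later sulfonylation and, as an alkoxide, could trigger Grob fragmentation of the 1,3-hydroxy sulfonate.

Step 12
Reactants: 17 silyl ether acetal
Product: 18 (4Z,8Z,12S)-4,9-dibromo-12-[(1S,2S,3S)-2-(tert-butyldimethylsilyloxy)-3-(prop-1-en-2-yl)cyclopentyl]-12-(tosyloxy)dodeca-4,8-dienal
Conditions: PPTS (cat.), acetone–H2O (10:1), 50 °C
Reagents that add atoms: water, O
Why: Mild acid-catalysed acetal hydrolysis unveils the second aldehyde (future C2 of ring B) without touching the secondary silyl ether, the sulfonate or the alkenes.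

Step 13
Reactants: 19 6-methylhept-5-enoic acid; 20 (R)-4-benzyl-1,3-thiazolidine-2-thione
Product: 21 (4R)-4-benzyl-3-(6-methylhept-5-enoyl)-1,3-thiazolidine-2-thione
Conditions: DCC, DMAP (cat.), CH2Cl2, 0 → 23 °C
Reagents that add atoms: none
Why: Steglich-type carbodiimide acylation of the auxiliary nitrogen gives the chiral N-acyl thiazolidinethione that carries all eight carbons of ring A and its isopropenyl group.

Step 14
Reactants: 18 aldehyde; 21 N-acyl thiazolidinethione
Product: 22 syn aldol adduct (2R,3S at the new stereodiad)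
Conditions: 21 (1.3 equiv), TiCl4, i-Pr2NEt, N-methyl-2-pyrrolidinone, CH2Cl2, 0 °C; then 18, −78 → 0 °C
Reagents that add atoms: none
Why: Evans-type syn aldol of the chlorotitanium Z-enolate through a Zimmerman–Traxler chair: the (R)-benzyl auxiliary shields one enolate face and gives the (2R,3S) adduct, which sets the ring A carbon that will bear ring B and the syn carbinol C2 (S), again the epimer required before inversion.

Step 15
Reactants: 22 aldol adduct
Product: 23 bis(4-methylbenzenesulfonate)
Conditions: TsCl, DABCO, CH2Cl2, 0 °C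
Reagents that add atoms: p-toluenesulfonyl chloride, Cc1ccc(cc1)S(=O)(=O)Cl
Why: Sulfonate ester formation under a weak, non-enolising amine base converts C2–OH into the second leaving group without β-elimination.

Step 16
Reactants: 23 bis-tosylate imide
Product: 24 α-branched β-tosyloxy aldehyde
Conditions: i-Bu2AlH (1.5 equiv), CH2Cl2, −78 °C; aq. KNaC4H4O6
Reagents that add atoms: none
Why: Hydride reduction of the activated N-acyl thiazolidinethione stops at the aldehyde and releases the auxiliary; sulfonates, silyl ether and bromoalkenes are inert at −78 °C.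

Step 17
Reactants: 24 aldehyde
Product: 25 ring A cyclopentanol [(1S,2S,3R)-2-hydroxy-3-(prop-1-en-2-yl)cyclopentyl unit]
Conditions: Me2AlCl (2 equiv), CH2Cl2, −78 → −20 °C
Reagents that add atoms: none
Why: Lewis acid-promoted intramolecular carbonyl-ene reaction of the aldehyde with the trisubstituted alkene: the concerted six-centre hydrogen transfer through a cis-fused bicyclic transition state places hydroxyl and isopropenyl cis, and the pseudo-equatorial α-substituent places the hydroxyl trans to the side chain, so both new ring A stereocentres follow from the aldol-derived centre.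

Step 18
Reactants: 25 ring A alcohol
Product: 26 bis(silyl ether) bis(tosylate) bis(Z-bromoalkene)
Conditions: TBSOTf, 2,6-lutidine, CH2Cl2, −78 → 0 °C
Reagents that add atoms: tert-butyldimethylsilyl trifluoromethanesulfonate, CC(C)(C)[Si](C)(C)OS(=O)(=O)C(F)(F)F
Why: Silyl ether formation removes the last acidic proton and prevents Grob fragmentation of the ring A 1,3-hydroxy sulfonate under the basic key step.

Step 19
Reactants: 26 bis(silyl ether) bis(tosylate) bis(Z-bromoalkene); 27 formaldehyde
Product: 30 bis-TBS ether of the target, via dilithio dialkenyl species 28 (not isolated), via dilithium bis(allylic alkoxide) 29 (not isolated)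
Conditions: t-BuLi (4.2 equiv), THF–Et2O, −95 °C, 10 min; CH2O (gas from cracked paraformaldehyde, excess), −95 → 0 °C; then HMPA, 40 °C
Reagents that add atoms: formaldehyde (second molecule, for the second ring), C=O
Why: t-BuLi exchanges both alkenyl bromides with retention to give 28, which adds to two molecules of formaldehyde to give the bis(allylic alkoxide) 29, and each alkoxide then displaces the toluenesulfonate at C2 (C2′); formaldehyde thus acts as a C-electrophile/O-nucleophile linchpin in a twofold anionic formal [4+2] annulation. The closest known reaction type is the Parham-type sequence of halogen–lithium exchange, carbonyl addition and intramolecular Williamson etherification. Rings B and C each close by a 6-exo-tet SN2 attack of O1 on C2 after the C5–C6 bond has formed intermolecularly. The new stereocentres C2 and C2′ arise by Walden inversion of the (S)-sulfonates set in steps 14 and 7, which gives the (R) configuration of the target at both. The step needs bromine–lithium exchange to outrun attack on the sulfonate esters (very fast exchange of alkenyl bromides at −95 °C, no acidic protons), O-alkylation to outrun E2 or Grob fragmentation (six-membered transition state, silyl caps on both ring hydroxyls), and retention of the Z geometry (configurationally stable trisubstituted alkenyllithiums, bromine placed cis to the chain in steps 3 and 4).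

Step 20
Reactants: 30 bis-TBS ether of the target
Product: 31 target CNP0267443.2
Conditions: TBAF, THF, 50 °C
Reagents that add atoms: none
Why: Fluoride-mediated cleavage of the two secondary silyl ethers (desilylation driven by the Si–F bond) frees both cyclopentanols without affecting the allylic ethers or the alkenes.

**Compound list**

1 | 2,5-dimethoxytetrahydrofuran (cis/trans mixture) | COC1CCC(OC)O1 | starting material
2 | butanedial (succinaldehyde) | O=CCCC=O | intermediate
3 | carbon tetrabromide (two molecules are incorporated in step 2) | BrC(Br)(Br)Br | starting material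
4 | 1,1,6,6-tetrabromohexa-1,5-diene | BrC(Br)=CCCC=C(Br)Br | intermediate
5 | [2-(1,3-dioxolan-2-yl)ethyl]zinc bromide | Br[Zn]CCC1OCCO1 | starting material
6 | 2-[(3Z)-3,8,8-tribromoocta-3,7-dien-1-yl]-1,3-dioxolane | BrC(Br)=CCC/C=C(Br)/CCC1OCCO1 | intermediate
7 | (3-ethoxy-3-oxopropyl)zinc bromide | CCOC(=O)CC[Zn]Br | starting material
8 | ethyl (4Z,8Z)-4,9-dibromo-11-(1,3-dioxolan-2-yl)undeca-4,8-dienoate | CCOC(=O)CC/C(Br)=C/CC/C=C(Br)/CCC1OCCO1 | intermediate
9 | (4Z,8Z)-4,9-dibromo-11-(1,3-dioxolan-2-yl)undeca-4,8-dienal | O=CCC/C(Br)=C/CC/C=C(Br)/CCC1OCCO1 | intermediate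
10 | cyclopenta-1,3-diene | C1=CC=CC1 | starting material
11 | (R)-(cyclopent-2-en-1-yl)trichlorosilane | Cl[Si](Cl)(Cl)[C@H]1C=CCC1 | intermediate
12 | (1S,4Z,8Z)-4,9-dibromo-1-[(1S)-cyclopent-2-en-1-yl]-11-(1,3-dioxolan-2-yl)undeca-4,8-dien-1-ol | O1CCOC1CC/C(Br)=C/CC/C=C(Br)/CC[C@@H]([C@H]2CCC=C2)O | intermediate
13 | 4-methylbenzenesulfonate of 12 | O1CCOC1CC/C(Br)=C/CC/C=C(Br)/CC[C@@H]([C@H]2CCC=C2)OS(=O)(=O)c3ccc(C)cc3 | intermediate
14 | tosylate 13 with the cyclopentene epoxidised on the face opposite to the side chain (6-oxabicyclo[3.1.0]hexan-2-yl group) | O1CCOC1CC/C(Br)=C/CC/C=C(Br)/CC[C@@H]([C@H]2CC[C@@H]3O[C@H]23)OS(=O)(=O)c4ccc(C)cc4 | intermediate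
15 | isopropenylmagnesium bromide | CC(=C)[Mg]Br | starting material
16 | (1S,4Z,8Z)-4,9-dibromo-11-(1,3-dioxolan-2-yl)-1-[(1S,2S,3S)-2-hydroxy-3-(prop-1-en-2-yl)cyclopentyl]undeca-4,8-dien-1-yl 4-methylbenzenesulfonate | O1CCOC1CC/C(Br)=C/CC/C=C(Br)/CC[C@@H]([C@H]2CC[C@@H](C(C)=C)[C@@H]2O)OS(=O)(=O)c3ccc(C)cc3 | intermediate
17 | tert-butyldimethylsilyl ether of 16 (ring D oxygen) | O1CCOC1CC/C(Br)=C/CC/C=C(Br)/CC[C@@H]([C@H]2CC[C@@H](C(C)=C)[C@@H]2O[Si](C)(C)C(C)(C)C)OS(=O)(=O)c3ccc(C)cc3 | intermediate
18 | (4Z,8Z,12S)-4,9-dibromo-12-[(1S,2S,3S)-2-(tert-butyldimethylsilyloxy)-3-(prop-1-en-2-yl)cyclopentyl]-12-(tosyloxy)dodeca-4,8-dienal | O=CCC/C(Br)=C/CC/C=C(Br)/CC[C@@H]([C@H]1CC[C@@H](C(C)=C)[C@@H]1O[Si](C)(C)C(C)(C)C)OS(=O)(=O)c2ccc(C)cc2 | intermediate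
19 | 6-methylhept-5-enoic acid | CC(C)=CCCCC(=O)O | starting material
20 | (R)-4-benzyl-1,3-thiazolidine-2-thione | S=C1N[C@H](Cc2ccccc2)CS1 | starting material
21 | (4R)-4-benzyl-3-(6-methylhept-5-enoyl)-1,3-thiazolidine-2-thione | CC(C)=CCCCC(=O)N1C(=S)SC[C@H]1Cc1ccccc1 | intermediate
22 | syn aldol adduct: N-acyl thiazolidinethione with (2R)-2-(4-methylpent-3-en-1-yl) and (3S)-3-hydroxy groups, carrying the (Z,Z)-dibromodiene chain and the ring D tosylate unit of 18 | CC(C)=CCC[C@H]([C@@H](O)CC/C(Br)=C/CC/C=C(Br)/CC[C@@H]([C@H]1CC[C@@H](C(C)=C)[C@@H]1O[Si](C)(C)C(C)(C)C)OS(=O)(=O)c2ccc(C)cc2)C(=O)N3C(=S)SC[C@H]3Cc4ccccc4 | intermediate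
23 | 3-O-tosylate of 22 (bis-tosylate) | CC(C)=CCC[C@H]([C@@H](OS(=O)(=O)c1ccc(C)cc1)CC/C(Br)=C/CC/C=C(Br)/CC[C@@H]([C@H]2CC[C@@H](C(C)=C)[C@@H]2O[Si](C)(C)C(C)(C)C)OS(=O)(=O)c3ccc(C)cc3)C(=O)N4C(=S)SC[C@H]4Cc5ccccc5 | intermediate
24 | aldehyde from 23: (2R)-2-(4-methylpent-3-en-1-yl)-(3S)-3-tosyloxy aldehyde with the same chain and ring D unit | CC(C)=CCC[C@H]([C@@H](OS(=O)(=O)c1ccc(C)cc1)CC/C(Br)=C/CC/C=C(Br)/CC[C@@H]([C@H]2CC[C@@H](C(C)=C)[C@@H]2O[Si](C)(C)C(C)(C)C)OS(=O)(=O)c3ccc(C)cc3)C=O | intermediate
25 | ene product: ring A [(1S,2S,3R)-2-hydroxy-3-(prop-1-en-2-yl)cyclopentyl] and ring D (silyl ether) joined by the (Z,Z)-dibromodiene chain with both C2 tosylates | C=C(C)[C@H]1CC[C@H]([C@@H](OS(=O)(=O)c2ccc(C)cc2)CC/C(Br)=C/CC/C=C(Br)/CC[C@@H]([C@H]3CC[C@@H](C(C)=C)[C@@H]3O[Si](C)(C)C(C)(C)C)OS(=O)(=O)c4ccc(C)cc4)[C@H]1O | intermediate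
26 | tert-butyldimethylsilyl ether of 25 (both ring hydroxyls silylated) | C=C(C)[C@H]1CC[C@H]([C@@H](OS(=O)(=O)c2ccc(C)cc2)CC/C(Br)=C/CC/C=C(Br)/CC[C@@H]([C@H]3CC[C@@H](C(C)=C)[C@@H]3O[Si](C)(C)C(C)(C)C)OS(=O)(=O)c4ccc(C)cc4)[C@H]1O[Si](C)(C)C(C)(C)C | intermediate
27 | formaldehyde (monomer, from commercial paraformaldehyde; two molecules are incorporated in step 19) | C=O | starting material
28 | dilithio dialkenyl species (both Br of 26 replaced by Li, geometry retained) | C=C(C)[C@H]1CC[C@H]([C@@H](OS(=O)(=O)c2ccc(C)cc2)CC/C([Li])=C/CC/C=C([Li])/CC[C@@H]([C@H]3CC[C@@H](C(C)=C)[C@@H]3O[Si](C)(C)C(C)(C)C)OS(=O)(=O)c4ccc(C)cc4)[C@H]1O[Si](C)(C)C(C)(C)C | intermediate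
29 | dilithium bis(allylic alkoxide) (each alkenyl carbon now bears CH2OLi) | C=C(C)[C@H]1CC[C@H]([C@@H](OS(=O)(=O)c2ccc(C)cc2)CC/C(CO[Li])=C/CC/C=C(CO[Li])/CC[C@@H]([C@H]3CC[C@@H](C(C)=C)[C@@H]3O[Si](C)(C)C(C)(C)C)OS(=O)(=O)c4ccc(C)cc4)[C@H]1O[Si](C)(C)C(C)(C)C | intermediate
30 | bis(tert-butyldimethylsilyl) ether of the target (rings B and C closed) | C=C(C)[C@H]1CC[C@H]([C@H]2CC/C(=C/CC/C=C3/CC[C@H]([C@H]4CC[C@@H](C(=C)C)[C@@H]4O[Si](C)(C)C(C)(C)C)OC3)CO2)[C@H]1O[Si](C)(C)C(C)(C)C | intermediate
31 | target CNP0267443.2 | C=C(C)[C@H]1CC[C@H]([C@H]2CC/C(=C/CC/C=C3/CC[C@H]([C@H]4CC[C@@H](C(=C)C)[C@@H]4O)OC3)CO2)[C@H]1O | target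

**Step count and risks**

Total step count: 20. Longest linear sequence: 18 (steps 1–5, 7–12, 14–20); steps 6 and 13 are one-step branches.

Steps most likely to fail:

Step 19. t-BuLi may attack the arenesulfonate esters (ortho-metalation or S–O cleavage) before the bromine–lithium exchange is complete, and the lithium alkoxides may displace the hindered secondary sulfonates too slowly, so that elimination competes with ring closure. The fallback sets out from 26. A twofold Stille coupling with (tributylstannyl)methanol (CCCC[Sn](CO)(CCCC)CCCC; Pd(PPh3)4, dioxane, 90 °C) forms both C5–C6 bonds with retention and gives the bis(hydroxymethyl) diene F1. NaH in THF–DMF (0 → 40 °C) then closes both rings by the same 6-exo-tet displacements with inversion, and the fallback comes back to the route at 30.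

Step 3. Coupling may occur at both dibromovinyl termini of the symmetric tetrabromide, and the trans-selectivity of the alkylzinc coupling may erode through over-reaction. The fallback sets out from 3 and 5 and breaks the symmetry through the starting material instead of through stoichiometry. Ramirez olefination of commercial methyl 4-oxobutanoate (COC(=O)CCC=O) with 3 and PPh3 gives methyl 5,5-dibromopent-4-enoate F2. Negishi coupling with 5 (PdCl2(DPEphos)) gives methyl (4Z)-5-bromo-7-(1,3-dioxolan-2-yl)hept-4-enoate F3. i-Bu2AlH at −78 °C gives (4Z)-5-bromo-7-(1,3-dioxolan-2-yl)hept-4-enal F4. A second Ramirez olefination with 3 comes back to the route at 6.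

Step 17. Under the Lewis acid the β-sulfonate may be lost from the α-branched aldehyde (elimination or ionisation) faster than the ene closure, which would also erode the cis selectivity. The fallback sets out from 22 and installs the leaving group only after ring A exists. Silylation (TESOTf, 2,6-lutidine, −78 °C) gives the triethylsilyl ether F5. i-Bu2AlH (−78 °C) gives the β-silyloxy aldehyde F6. The Me2AlCl ene closure gives the cyclopentanol F7, and TBSOTf/2,6-lutidine gives the silyl ether F8. Selective removal of the triethylsilyl group (PPTS, MeOH, 0 °C) gives the C2 alcohol F9. Tosylation (TsCl, DABCO) comes back to the route at 26.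

**Further compounds**

F1 | step 19 | bis(hydroxymethyl) diene (26 with each Br replaced by CH2OH) | C=C(C)[C@H]1CC[C@H]([C@@H](OS(=O)(=O)c2ccc(C)cc2)CC/C(CO)=C/CC/C=C(CO)/CC[C@@H]([C@H]3CC[C@@H](C(C)=C)[C@@H]3O[Si](C)(C)C(C)(C)C)OS(=O)(=O)c4ccc(C)cc4)[C@H]1O[Si](C)(C)C(C)(C)C
F2 | step 3 | methyl 5,5-dibromopent-4-enoate | COC(=O)CCC=C(Br)Br
F3 | step 3 | methyl (4Z)-5-bromo-7-(1,3-dioxolan-2-yl)hept-4-enoate | COC(=O)CC/C=C(Br)/CCC1OCCO1
F4 | step 3 | (4Z)-5-bromo-7-(1,3-dioxolan-2-yl)hept-4-enal | O=CCC/C=C(Br)/CCC1OCCO1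
F5 | step 17 | triethylsilyl ether of aldol adduct 22 | CC(C)=CCC[C@H]([C@@H](O[Si](CC)(CC)CC)CC/C(Br)=C/CC/C=C(Br)/CC[C@@H]([C@H]1CC[C@@H](C(C)=C)[C@@H]1O[Si](C)(C)C(C)(C)C)OS(=O)(=O)c2ccc(C)cc2)C(=O)N3C(=S)SC[C@H]3Cc4ccccc4
F6 | step 17 | β-triethylsilyloxy aldehyde from F5 | CC(C)=CCC[C@H]([C@@H](O[Si](CC)(CC)CC)CC/C(Br)=C/CC/C=C(Br)/CC[C@@H]([C@H]1CC[C@@H](C(C)=C)[C@@H]1O[Si](C)(C)C(C)(C)C)OS(=O)(=O)c2ccc(C)cc2)C=O
F7 | step 17 | ring A cyclopentanol with C2 triethylsilyl ether | C=C(C)[C@H]1CC[C@H]([C@@H](O[Si](CC)(CC)CC)CC/C(Br)=C/CC/C=C(Br)/CC[C@@H]([C@H]2CC[C@@H](C(C)=C)[C@@H]2O[Si](C)(C)C(C)(C)C)OS(=O)(=O)c3ccc(C)cc3)[C@H]1O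
F8 | step 17 | tert-butyldimethylsilyl ether of F7 | C=C(C)[C@H]1CC[C@H]([C@@H](O[Si](CC)(CC)CC)CC/C(Br)=C/CC/C=C(Br)/CC[C@@H]([C@H]2CC[C@@H](C(C)=C)[C@@H]2O[Si](C)(C)C(C)(C)C)OS(=O)(=O)c3ccc(C)cc3)[C@H]1O[Si](C)(C)C(C)(C)C
F9 | step 17 | C2 alcohol from F8 | C=C(C)[C@H]1CC[C@H]([C@@H](O)CC/C(Br)=C/CC/C=C(Br)/CC[C@@H]([C@H]2CC[C@@H](C(C)=C)[C@@H]2O[Si](C)(C)C(C)(C)C)OS(=O)(=O)c3ccc(C)cc3)[C@H]1O[Si](C)(C)C(C)(C)C
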